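**Plan**

1. Numbering: decalin C1–C10 (ring A = C1–C5 and C10, ring B = C5–C10; C4 bears the gem-dimethyl group, C8 and C10 one methyl each), chain C11–C15, butenolide C16 (ylidene carbon) to C19. Dec = (4aS,8aS)-2,5,5,8a-tetramethyl-3,4,4a,5,6,7,8,8a-octahydronaphthalen-1-yl.
2. Cuts: (a) lactone O–C16 and C16–C17 (butenolide from a terminal enynol and (Z)-3-iodobut-2-enoic acid); (b) C12–C13 and C9–C11 (two cross-couplings on a decalin enol triflate); (c) C1–C2 and C3–C4 of ring A in one operation; (d) C10–C1 and C10–CH3 (two enolate alkylations).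
3. Forward: ring B is (R)-carvone; C10 is made quaternary; ring A is annulated with acrolein as the C2–C3 unit; the C1 oxygen and the C2 formyl group are removed; the decalone becomes its enol triflate; the chain is joined C11/C12, then C13; the butenolide ring is closed last.
4. Enabling feature: C4 is a gem-dimethyl quaternary carbon on the ring-fusion CH (C5), which makes it the Markovnikov carbon of carvone's isopropenyl group. C1 is a CH2 on quaternary C10 and can be carried as an aldehyde. The two are 1,4-related across the C5–C10 bond of ring B, so a tertiary C4 radical and a C1 carbonyl can be bridged by a two-carbon acceptor.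
5. Stereochemistry: C5 comes from (R)-carvone; C10 from alkylation anti to the isopropenyl group, which also fixes the trans fusion (5S,10S); 13E from a Z-selective bromo-Wittig reaction followed by stereoretentive coupling; the Z ylidene bond from anti-addition of the carboxylate across the alkyne.

Key step: step 4

Remark on the chemistry: centres that are erased again are carried as epimer mixtures (C6 of the methylated carvone, drawn as its major trans epimer; C1/C2 of the annulation product and its mesylate and C8 of the saturated decalone, left open in the SMILES), and all numbered starting materials are taken as commercial.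

**Route**

Step 1
Reactants: 1 (R)-(−)-carvone, (5R)-2-methyl-5-(prop-1-en-2-yl)cyclohex-2-en-1-one
Product: 3 (5R,6S)-2,6-dimethyl-5-(prop-1-en-2-yl)cyclohex-2-en-1-one (trans-6-methylcarvone), via lithium dienolate 2 (not isolated)
Conditions: LDA (1.1 equiv), THF, −78 °C; MeI, −78 → 0 °C
Reagents that add atoms: iodomethane, CI; lithium diisopropylamide, [Li+].CC(C)[N-]C(C)C (lithium stays in 2 only)
Why: Kinetic α′-deprotonation of the enone and SN2 methylation of the cross-conjugated dienolate (enolate alkylation) should place the methyl group mainly trans to the isopropenyl group, and the minor epimer is harmless because this centre is planarised again in step 2.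

Step 2
Reactants: 3 (5R,6S)-2,6-dimethyl-5-(prop-1-en-2-yl)cyclohex-2-en-1-one
Product: 5 (5S,6R)-6-(hydroxymethyl)-2,6-dimethyl-5-(prop-1-en-2-yl)cyclohex-2-en-1-one, via lithium enolate 4 (not isolated)
Conditions: LDA (1.2 equiv), THF, −78 °C; CH2O (gas, from cracked paraformaldehyde), −78 °C; AcOH quench at −78 °C
Reagents that add atoms: formaldehyde, C=O; lithium diisopropylamide, [Li+].CC(C)[N-]C(C)C (lithium stays in 4 only)
Why: The tetrasubstituted enolate should undergo aldol addition to monomeric formaldehyde on the face anti to the neighbouring isopropenyl group, which sets quaternary C10 with the methyl group cis and the hydroxymethyl group (future C1) trans to the isopropenyl group (future C4), as the trans ring fusion requires.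

Step 3
Reactants: 5 (5S,6R)-6-(hydroxymethyl)-2,6-dimethyl-5-(prop-1-en-2-yl)cyclohex-2-en-1-one
Product: 6 (1R,6S)-1,3-dimethyl-2-oxo-6-(prop-1-en-2-yl)cyclohex-3-ene-1-carbaldehyde
Conditions: Dess–Martin periodinane (1.3 equiv), CH2Cl2, 0 °C → rt
Reagents that add atoms: none
Why: Dess–Martin oxidation of the neopentyl primary alcohol should give the aldehyde under neutral conditions, and the product cannot enolise between its two carbonyl groups because C10 is quaternary.

Step 4
Reactants: 6 (1R,6S)-1,3-dimethyl-2-oxo-6-(prop-1-en-2-yl)cyclohex-3-ene-1-carbaldehyde; 7 acrolein (prop-2-enal, 3 equiv)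
Product: 9 (4aS,8aR)-1-hydroxy-4,4,7,8a-tetramethyl-8-oxo-1,2,3,4,4a,5,8,8a-octahydronaphthalene-2-carbaldehyde, via Giese adduct enolate 8 (not isolated)
Conditions: Fe(acac)3 (30 mol %), PhSiH3 (2.5 equiv), EtOH–(CH2OH)2, 0 °C → rt, slow addition of 7
Reagents that add atoms: none
Why: An iron hydride formed from Fe(acac)3 and PhSiH3 transfers a hydrogen atom to the CH2 terminus of the isopropenyl group, the tertiary C4 radical adds to the β-carbon of acrolein (C3–C4 bond, Giese addition), the α-formyl radical is reduced by divalent iron to an enolate (radical–polar crossover), and this enolate adds to the C1 aldehyde on C10 (C1–C2 bond). The closest known reaction type is the iron-hydride-initiated radical–polar crossover annulation of γ,δ-unsaturated aldehydes with enones and enals, of which 6 (aldehyde carbon C1, alkene carbon C4) is a cyclic example. Ring A closes by a 6-(enolexo)-exo-trig aldol addition through a chair-like transition state. The only new stereocentres, C1 and C2, are set by that transition state but are not needed, since both are erased in steps 5 to 7; C4 is not stereogenic, and the trans ring fusion follows from the trans disposition of the C5 isopropenyl and C10 formyl groups fixed in steps 1 and 2. The step needs hydrogen-atom transfer to the 1,1-disubstituted alkene in preference to the conjugated C7=C8 bond, capture of the tertiary radical by acrolein, and aldol closure on the aldehyde and not on the C9 ketone; these should be secured by the higher reactivity of the electron-rich isopropenyl group toward the hydride, the excess of the unhindered acceptor, and the far greater electrophilicity of the aldehyde (closure on C9 would also build a strained bicyclo[2.2.2]octane).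

Step 5
Reactants: 9 (4aS,8aR)-1-hydroxy-4,4,7,8a-tetramethyl-8-oxo-1,2,3,4,4a,5,8,8a-octahydronaphthalene-2-carbaldehyde
Product: 11 (4aS,8aS)-4,4,7,8a-tetramethyl-8-oxo-3,4,4a,5,8,8a-hexahydronaphthalene-2-carbaldehyde, via mesylate 10 (not isolated)
Conditions: MsCl (1.5 equiv), Et3N (3 equiv), CH2Cl2, 0 °C; then DBU (2 equiv), rt
Reagents that add atoms: methanesulfonyl chloride, CS(=O)(=O)Cl (its atoms stay in 10 only)
Why: Mesylation of the β-hydroxy aldehyde followed by base-induced E1cB elimination should give the conjugated enal, the only possible direction because C10 carries no hydrogen.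

Step 6
Reactants: 11 (4aS,8aS)-4,4,7,8a-tetramethyl-8-oxo-3,4,4a,5,8,8a-hexahydronaphthalene-2-carbaldehyde
Product: 12 (4aS,8aS)-2,5,5,8a-tetramethyl-4a,5,6,8a-tetrahydronaphthalen-1(4H)-one
Conditions: RhCl(PPh3)3 (1.1 equiv), PhCN, 130 °C
Reagents that add atoms: none
Why: Tsuji–Wilkinson decarbonylation (oxidative addition of the formyl C–H bond to monovalent rhodium, CO extrusion, C–H reductive elimination) should remove the formyl carbon and leave a ring A alkene whose position does not matter for step 7.

Step 7
Reactants: 12 (4aS,8aS)-2,5,5,8a-tetramethyl-4a,5,6,8a-tetrahydronaphthalen-1(4H)-one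
Product: 13 (4aS,8aS)-2,5,5,8a-tetramethyloctahydronaphthalen-1(2H)-one
Conditions: H2 (1 atm), 10% Pd/C, EtOAc, rt
Reagents that add atoms: none
Why: Heterogeneous catalytic hydrogenation should saturate both the ring A alkene and the conjugated C7=C8 bond but not the ketone, and the new C8 centre forms as a mixture that is erased in step 8.

Step 8
Reactants: 13 (4aS,8aS)-2,5,5,8a-tetramethyloctahydronaphthalen-1(2H)-one
Product: 15 (4aS,8aS)-2,5,5,8a-tetramethyl-3,4,4a,5,6,7,8,8a-octahydronaphthalen-1-yl trifluoromethanesulfonate, via potassium enolate 14 (not isolated)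
Conditions: KHMDS (1.3 equiv), THF, −78 °C; PhNTf2 (1.3 equiv), −78 → 0 °C
Reagents that add atoms: N-phenylbis(trifluoromethanesulfonimide), O=S(=O)(N(c1ccccc1)S(=O)(=O)C(F)(F)F)C(F)(F)F; potassium bis(trimethylsilyl)amide, [K+].C[Si](C)(C)[N-][Si](C)(C)C (potassium stays in 14 only)
Why: The ketone can enolise only toward C8 because C10 is quaternary, so O-triflation of the potassium enolate (enol triflate formation) should give the tetrasubstituted C8=C9 triflate regiospecifically.

Step 9
Reactants: 15 (4aS,8aS)-2,5,5,8a-tetramethyl-3,4,4a,5,6,7,8,8a-octahydronaphthalen-1-yl trifluoromethanesulfonate; 16 tributyl(vinyl)stannane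
Product: 17 (4aS,8aS)-1-ethenyl-2,5,5,8a-tetramethyl-3,4,4a,5,6,7,8,8a-octahydronaphthalene
Conditions: Pd(PPh3)4 (5 mol %), LiCl (3 equiv), THF, reflux
Reagents that add atoms: none
Why: Stille coupling of the hindered enol triflate with the vinylstannane at zerovalent palladium, with LiCl to assist oxidative addition and transmetalation, should give the 1,3-diene and so install C11 and C12.

Step 10
Reactants: 18 ethyl (triphenylphosphoranylidene)acetate; 19 3-[tri(propan-2-yl)silyl]prop-2-ynal
Product: 21 ethyl (2Z)-2-bromo-5-[tri(propan-2-yl)silyl]pent-2-en-4-ynoate, via bromo ylide 20 (not isolated)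
Conditions: NBS (1.05 equiv), CH2Cl2, −20 °C; then 19, −20 °C → rt
Reagents that add atoms: N-bromosuccinimide, O=C1CCC(=O)N1Br
Why: Bromination of the stabilised ylide and Wittig olefination of the ynal by the bromo ylide should give mainly the Z bromo enoate, in which the ester is trans to the alkynyl group as usual for stabilised ylides.

Step 11
Reactants: 17 (4aS,8aS)-1-ethenyl-2,5,5,8a-tetramethyl-3,4,4a,5,6,7,8,8a-octahydronaphthalene; 21 ethyl (2Z)-2-bromo-5-[tri(propan-2-yl)silyl]pent-2-en-4-ynoate
Product: 23 ethyl (2E)-2-[2-(Dec)ethyl]-5-[tri(propan-2-yl)silyl]pent-2-en-4-ynoate, via alkylborane 22 (not isolated)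
Conditions: 9-BBN (1.2 equiv), THF, 0 °C → rt; then 21, PdCl2(dppf) (5 mol %), AsPh3 (10 mol %), Cs2CO3 (3 equiv), DMF–H2O, rt
Reagents that add atoms: 9-borabicyclo[3.3.1]nonane, B1C2CCCC1CCC2 (boron cage stays in 22 only; one hydrogen remains in 23)
Why: 9-BBN should hydroborate only the terminal vinyl carbon (the tetrasubstituted ring alkene is inert), and B-alkyl Suzuki–Miyaura coupling of the primary alkylborane with the bromo enoate proceeds with retention at the alkenyl carbon, so C12 ends cis to the alkynyl group and the ester trans to it (13E).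

Step 12
Reactants: 23 ethyl (2E)-2-[2-(Dec)ethyl]-5-[tri(propan-2-yl)silyl]pent-2-en-4-ynoate
Product: 24 (2E)-2-[2-(Dec)ethyl]-5-[tri(propan-2-yl)silyl]pent-2-en-4-yn-1-ol
Conditions: DIBAL-H (2.5 equiv), CH2Cl2, −78 → 0 °C; Rochelle salt work-up
Reagents that add atoms: none
Why: DIBAL-H should reduce the conjugated ester by 1,2-addition to the allylic alcohol without touching the silyl alkyne or the alkenes.

Step 13
Reactants: 24 (2E)-2-[2-(Dec)ethyl]-5-[tri(propan-2-yl)silyl]pent-2-en-4-yn-1-ol
Product: 25 (2E)-2-[2-(Dec)ethyl]pent-2-en-4-yn-1-ol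
Conditions: TBAF (1.2 equiv), THF, 0 °C
Reagents that add atoms: none
Why: Fluoride-induced protodesilylation should free the terminal alkyne, and the allylic alcohol needs no protection.

Step 14
Reactants: 26 but-2-ynoic acid
Product: 27 (2Z)-3-iodobut-2-enoic acid
Conditions: NaI (1.6 equiv), AcOH, 110 °C
Reagents that add atoms: sodium iodide, [Na+].[I-]
Why: Conjugate anti-hydroiodination of the alkynoic acid (iodide addition at C3, anti protonation) should give the Z acid with iodine cis to the carboxyl group.

Step 15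
Reactants: 25 (2E)-2-[2-(Dec)ethyl]pent-2-en-4-yn-1-ol; 27 (2Z)-3-iodobut-2-enoic acid
Product: 29 (5Z)-5-[(2E)-3-(hydroxymethyl)-5-(Dec)pent-2-en-1-ylidene]-4-methylfuran-2(5H)-one, via enynoic acid 28 (not isolated)
Conditions: PdCl2(PPh3)2 (5 mol %), CuI (10 mol %), Et3N, MeCN, rt, degassed, dark
Reagents that add atoms: none
Why: Sonogashira coupling at zerovalent palladium followed in the flask by 5-exo-dig anti-addition of the carboxylate across the activated alkyne (tandem coupling–lactonisation) should close the butenolide and give the Z ylidene bond, leaving the 13E alkene and the free alcohol untouched.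

**Compound list**

1 | (R)-(−)-carvone, (5R)-2-methyl-5-(prop-1-en-2-yl)cyclohex-2-en-1-one | CC1=CC[C@@H](C(C)=C)CC1=O | starting material
2 | kinetic lithium dienolate of 1 (O–Li on the carbonyl carbon, new C=C toward the ring CH2 next to the isopropenyl carbon) | CC1=CC[C@@H](C(C)=C)C=C1O[Li] | intermediate
3 | (5R,6S)-2,6-dimethyl-5-(prop-1-en-2-yl)cyclohex-2-en-1-one (major trans epimer drawn) | CC1=CC[C@@H](C(C)=C)[C@H](C)C1=O | intermediate
4 | lithium enolate of 3 (tetrasubstituted enolate toward the methyl-bearing carbon) | CC1=CC[C@@H](C(C)=C)C(C)=C1O[Li] | intermediate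
5 | (5S,6R)-6-(hydroxymethyl)-2,6-dimethyl-5-(prop-1-en-2-yl)cyclohex-2-en-1-one | CC1=CC[C@@H](C(C)=C)[C@](C)(CO)C1=O | intermediate
6 | (1R,6S)-1,3-dimethyl-2-oxo-6-(prop-1-en-2-yl)cyclohex-3-ene-1-carbaldehyde | CC1=CC[C@@H](C(C)=C)[C@](C)(C=O)C1=O | intermediate
7 | acrolein (prop-2-enal) | C=CC=O | starting material
8 | Giese adduct enolate: iron-bound enolate (drawn as the free anion) of (1R,6S)-1,3-dimethyl-6-(2-methyl-5-oxopentan-2-yl)-2-oxocyclohex-3-ene-1-carbaldehyde | CC1=CC[C@@H](C(C)(C)CC=C[O-])[C@](C)(C=O)C1=O | intermediate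
9 | (4aS,8aR)-1-hydroxy-4,4,7,8a-tetramethyl-8-oxo-1,2,3,4,4a,5,8,8a-octahydronaphthalene-2-carbaldehyde (trans-fused; epimers at the carbinol and formyl carbons) | O=C1C(C)=CC[C@H]2C(C)(C)CC(C=O)C(O)[C@]12C | intermediate
10 | (4aS,8aR)-2-formyl-4,4,7,8a-tetramethyl-8-oxo-1,2,3,4,4a,5,8,8a-octahydronaphthalen-1-yl methanesulfonate | O=C1C(C)=CC[C@H]2C(C)(C)CC(C=O)C(OS(C)(=O)=O)[C@]12C | intermediate
11 | (4aS,8aS)-4,4,7,8a-tetramethyl-8-oxo-3,4,4a,5,8,8a-hexahydronaphthalene-2-carbaldehyde | O=C1C(C)=CC[C@H]2C(C)(C)CC(C=O)=C[C@]12C | intermediate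
12 | (4aS,8aS)-2,5,5,8a-tetramethyl-4a,5,6,8a-tetrahydronaphthalen-1(4H)-one | O=C1C(C)=CC[C@H]2C(C)(C)CC=C[C@]12C | intermediate
13 | (4aS,8aS)-2,5,5,8a-tetramethyloctahydronaphthalen-1(2H)-one (epimers at C2 of the ring, terpenoid C8) | O=C1C(C)CC[C@H]2C(C)(C)CCC[C@]12C | intermediate
14 | potassium enolate of 13 (C8=C9 enolate) | [K]OC1=C(C)CC[C@H]2C(C)(C)CCC[C@]12C | intermediate
15 | (4aS,8aS)-2,5,5,8a-tetramethyl-3,4,4a,5,6,7,8,8a-octahydronaphthalen-1-yl trifluoromethanesulfonate (Dec–OTf) | O=S(=O)(OC1=C(C)CC[C@H]2C(C)(C)CCC[C@]12C)C(F)(F)F | intermediate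
16 | tributyl(vinyl)stannane | C=C[Sn](CCCC)(CCCC)CCCC | starting material
17 | (4aS,8aS)-1-ethenyl-2,5,5,8a-tetramethyl-3,4,4a,5,6,7,8,8a-octahydronaphthalene (Dec–CH=CH2) | C=CC1=C(C)CC[C@H]2C(C)(C)CCC[C@]12C | intermediate
18 | ethyl (triphenylphosphoranylidene)acetate | CCOC(=O)C=P(c1ccccc1)(c1ccccc1)c1ccccc1 | starting material
19 | 3-[tri(propan-2-yl)silyl]prop-2-ynal | CC(C)[Si](C#CC=O)(C(C)C)C(C)C | starting material
20 | ethyl bromo(triphenylphosphoranylidene)acetate | CCOC(=O)C(Br)=P(c1ccccc1)(c1ccccc1)c1ccccc1 | intermediate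
21 | ethyl (2Z)-2-bromo-5-[tri(propan-2-yl)silyl]pent-2-en-4-ynoate | CCOC(=O)/C(Br)=C/C#C[Si](C(C)C)(C(C)C)C(C)C | intermediate
22 | 9-[2-(Dec)ethyl]-9-borabicyclo[3.3.1]nonane | C(CC1=C(C)CC[C@H]2C(C)(C)CCC[C@]12C)B1C2CCCC1CCC2 | intermediate
23 | ethyl (2E)-2-[2-(Dec)ethyl]-5-[tri(propan-2-yl)silyl]pent-2-en-4-ynoate | CCOC(=O)/C(CCC1=C(C)CC[C@H]2C(C)(C)CCC[C@]12C)=C/C#C[Si](C(C)C)(C(C)C)C(C)C | intermediate
24 | (2E)-2-[2-(Dec)ethyl]-5-[tri(propan-2-yl)silyl]pent-2-en-4-yn-1-ol | OC/C(CCC1=C(C)CC[C@H]2C(C)(C)CCC[C@]12C)=C/C#C[Si](C(C)C)(C(C)C)C(C)C | intermediate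
25 | (2E)-2-[2-(Dec)ethyl]pent-2-en-4-yn-1-ol | OC/C(CCC1=C(C)CC[C@H]2C(C)(C)CCC[C@]12C)=C/C#C | intermediate
26 | but-2-ynoic acid | CC#CC(=O)O | starting material
27 | (2Z)-3-iodobut-2-enoic acid | C/C(I)=C/C(=O)O | intermediate
28 | (2Z,6E)-7-(hydroxymethyl)-3-methyl-9-(Dec)nona-2,6-dien-4-ynoic acid | OC(=O)/C=C(/C)C#C/C=C(/CO)CCC1=C(C)CC[C@H]2C(C)(C)CCC[C@]12C | intermediate
29 | (5Z)-5-[(2E)-3-(hydroxymethyl)-5-(Dec)pent-2-en-1-ylidene]-4-methylfuran-2(5H)-one | CC1=CC(=O)O/C1=C\C=C(\CO)CCC1=C(C)CC[C@H]2C(C)(C)CCC[C@]12C | target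

**Count and risks**

Total step count: 15. Longest linear sequence: 13 steps (steps 1–9, 11, 12, 13 and 15).

Steps most likely to fail:

1. Step 4. After the Giese addition the α-formyl radical may be quenched by hydrogen-atom transfer faster than it is reduced to the enolate, or the aldolate may revert, so that ring A does not close in the flask; acrolein may also be lost to oligomerisation. Fallback: setting out from 6, the iron hydride conditions are used only for the reductive Giese coupling with 7, which should give the open-chain keto dialdehyde (1R,6S)-1,3-dimethyl-6-(2-methyl-5-oxopentan-2-yl)-2-oxocyclohex-3-ene-1-carbaldehyde F1. Ring A is then closed in a separate operation by an amine-salt-mediated intramolecular aldol condensation (piperidinium acetate, benzene, 60 °C). Only the new aldehyde can form an enamine, and the neopentyl aldehyde on C10 is the acceptor. This should give enal 11 directly, where the route is rejoined and step 5 is no longer needed.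

2. Step 11. Hydroboration of the hindered conjugated diene may be incomplete, or transmetalation of the bulky alkylborane may be slow, so that protodeboronation and reduction of the bromo enoate compete. Fallback: setting out from triflate 15 and by-passing 17, Negishi coupling with commercial (4-ethoxy-4-oxobutyl)zinc bromide (Pd(OAc)2, SPhos, THF–NMP, 60 °C) should give ethyl 4-(Dec)butanoate F2. Its lithium enolate (LDA, THF, −78 °C) is added to aldehyde 19 to give ethyl 2-[2-(Dec)ethyl]-3-hydroxy-5-[tri(propan-2-yl)silyl]pent-4-ynoate F3. Mesylation (MsCl, Et3N) gives ethyl 2-[2-(Dec)ethyl]-3-[(methylsulfonyl)oxy]-5-[tri(propan-2-yl)silyl]pent-4-ynoate F4, and E1cB elimination with DBU should give mainly the conjugated E ester 23, where the route is rejoined; a minor Z isomer would be removed by chromatography.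

3. Step 15. A competing 6-endo closure to the isomeric 2-pyranone and base- or light-induced isomerisation of the ylidene bond may occur under the Pd/Cu/amine conditions. Fallback: setting out from 25, coupling and ring closure are separated. Acid 27 is esterified (MeI, K2CO3, DMF) to methyl (2Z)-3-iodobut-2-enoate F5. Sonogashira coupling of it with 25 (PdCl2(PPh3)2, CuI, Et3N, THF) should give methyl (2Z,6E)-7-(hydroxymethyl)-3-methyl-9-(Dec)nona-2,6-dien-4-ynoate F6. Saponification (LiOH, THF–H2O, then mild acidification) gives acid 28, now isolated. It is cyclised with catalytic AgNO3 (acetone, rt, dark) by 5-exo-dig anti-oxymetalation, a closure known to favour the Z ylidene butenolide over the pyranone, and the route is rejoined at 29.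

Further compounds
F1 | step 4 | (1R,6S)-1,3-dimethyl-6-(2-methyl-5-oxopentan-2-yl)-2-oxocyclohex-3-ene-1-carbaldehyde | CC1=CC[C@@H](C(C)(C)CCC=O)[C@](C)(C=O)C1=O
F2 | step 11 | ethyl 4-(Dec)butanoate | CCOC(=O)CCCC1=C(C)CC[C@H]2C(C)(C)CCC[C@]12C
F3 | step 11 | ethyl 2-[2-(Dec)ethyl]-3-hydroxy-5-[tri(propan-2-yl)silyl]pent-4-ynoate | CCOC(=O)C(CCC1=C(C)CC[C@H]2C(C)(C)CCC[C@]12C)C(O)C#C[Si](C(C)C)(C(C)C)C(C)C
F4 | step 11 | ethyl 2-[2-(Dec)ethyl]-3-[(methylsulfonyl)oxy]-5-[tri(propan-2-yl)silyl]pent-4-ynoate | CCOC(=O)C(CCC1=C(C)CC[C@H]2C(C)(C)CCC[C@]12C)C(OS(C)(=O)=O)C#C[Si](C(C)C)(C(C)C)C(C)C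
F5 | step 15 | methyl (2Z)-3-iodobut-2-enoate | COC(=O)/C=C(/C)I
F6 | step 15 | methyl (2Z,6E)-7-(hydroxymethyl)-3-methyl-9-(Dec)nona-2,6-dien-4-ynoate | COC(=O)/C=C(/C)C#C/C=C(/CO)CCC1=C(C)CC[C@H]2C(C)(C)CCC[C@]12C
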